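**Retrosynthetic overview**

Numbering (icetexane): ring A is C1–C5/C10; ring B is C5, C6, C7, C8, C9, C20, C10; ring C is C8, C9, C11–C14; the lactone is C19(=O)–O–C6. The route rests on ring B: its two arene carbons C8 and C9 sit between C7 (next to the oxygenated C6) and C20, so ring B is a cyclopentane-1,3-dione (C6, C7, C20 on C5 and C10) with an aryne C8≡C9 inserted into the C7–C20 bond.
Target ⇒ C1 desilylation, O12 demethylation and Teuber oxidation of a C11 phenol ⇒ C10=C20 from the C20 ketone through its enol triflate ⇒ enol lactone C19–O–C6=C7 from the C6 ketone and the C19 acid ⇒ benzo-fused cycloheptanedione.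
Benzo-fused cycloheptanedione ⇒ aryne C–C insertion (acyl-alkylation) ⇒ cis-hydrindane-1,3-dione (C1 silyl ether, C4 methyl and tert-butyl ester) + ortho-silylaryl triflate carrying C11 allyloxy, C12 methoxy and C13 isopropyl.
Hydrindanedione ⇒ C4 methylation of the all-cis endo Diels–Alder adduct of cyclopent-4-ene-1,3-dione and a (2E,4E)-5-silyloxypenta-2,4-dienoate; silyl triflate ⇒ 2-isopropylphenol by two ortho-oxygenations.
Ring order: ring A together with the five-membered dione ring (cycloaddition), then ring C joined and ring B formed by two-carbon ring expansion, then the lactone ring, last the quinone.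

Key step: step 13

Assumption: the oxazaborolidinium catalyst of step 3 is used as the enantiomer that gives the (3aR,4S,7R,7aS) adduct; the sense of induction is read from the first run.

Remark: the C4 methyl group is put in after the cycloaddition, because a diene terminus that carries the ester and a (Z)-methyl group would be a sluggish diene; O11 is carried as an allyl ether and C19 as a tert-butyl ester so that both can be released without base or strong acid.

**Route**

Step 1
Reactants: 1 1,1,3,3-tetramethoxypropane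
Product: 3 (2E)-3-[(tert-butyldimethylsilyl)oxy]prop-2-enal, via sodium malonaldehyde enolate 2 (not isolated)
Conditions: 1 M HCl, H2O, 50 °C; NaOH to pH 10, evaporate; tBuMe2SiCl, MeCN, 23 °C
Reagents that add atoms: water O; tert-butyldimethylsilyl chloride CC(C)(C)[Si](C)(C)Cl; sodium hydroxide [Na+].[OH-] (Na of 2 only)
Why: acetal hydrolysis gives malonaldehyde, and O-silylation of its sodium enolate (silyl enol ether formation) should give the (E)-configured vinylogous silyl formate.

Step 2
Reactants: 3 (2E)-3-[(tert-butyldimethylsilyl)oxy]prop-2-enal; 4 tert-butyl (triphenyl-λ5-phosphanylidene)acetate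
Product: 5 tert-butyl (2E,4E)-5-[(tert-butyldimethylsilyl)oxy]penta-2,4-dienoate
Conditions: toluene, 60 °C
Reagents that add atoms: none
Why: Wittig olefination with the stabilised ylide should give the (2E)-enoate, while the (4E) silyl enol ether geometry is carried over from 3.

Step 3
Reactants: 5 tert-butyl (2E,4E)-5-[(tert-butyldimethylsilyl)oxy]penta-2,4-dienoate; 6 cyclopent-4-ene-1,3-dione
Product: 7 tert-butyl (3aR,4S,7R,7aS)-7-[(tert-butyldimethylsilyl)oxy]-1,3-dioxo-2,3,3a,4,7,7a-hexahydro-1H-indene-4-carboxylate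
Conditions: 3,3-diphenyl-1-(2-methylphenyl)tetrahydro-1H,3H-pyrrolo[1,2-c][1,3,2]oxazaborole (20 mol%, antipode chosen for the (3aR,4S,7R,7aS) adduct), (CF3SO2)2NH (18 mol%), CH2Cl2, −78 → −40 °C
Reagents that add atoms: none
Why: a chiral oxazaborolidinium-catalysed endo Diels–Alder reaction of the (E,E)-1-silyloxy diene with the cis enedione should place the C1 silyloxy group, the C4 ester and the ring-fusion carbonyl carbons C6 and C20 on one face (C1, C5 and C10 are set here, C4 is reset in step 5), and shielding of one enantioface of the dione by the catalyst fixes the absolute configuration.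

Step 4
Reactants: 7 tert-butyl (3aR,4S,7R,7aS)-7-[(tert-butyldimethylsilyl)oxy]-1,3-dioxo-2,3,3a,4,7,7a-hexahydro-1H-indene-4-carboxylate
Product: 8 tert-butyl (3aR,4S,7R,7aS)-7-[(tert-butyldimethylsilyl)oxy]-1,3-dioxooctahydro-1H-indene-4-carboxylate
Conditions: H2 (1 atm), Pd/C (10% palladium on carbon), EtOAc, 23 °C
Reagents that add atoms: none
Why: heterogeneous hydrogenation should saturate the cis-disubstituted C2=C3 alkene, and the enolised 1,3-dione, the silyl ether and the tert-butyl ester are inert to it.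

Step 5
Reactants: 8 tert-butyl (3aR,4S,7R,7aS)-7-[(tert-butyldimethylsilyl)oxy]-1,3-dioxooctahydro-1H-indene-4-carboxylate
Product: 10 tert-butyl (3aR,4S,7R,7aS)-7-[(tert-butyldimethylsilyl)oxy]-4-methyl-1,3-dioxooctahydro-1H-indene-4-carboxylate, via dilithium dianion 9 (not isolated)
Conditions: LiN(iPr)2 (2.4 equiv), THF/DMPU, −78 °C; MeI (1.2 equiv), −78 → −40 °C; AcOH
Reagents that add atoms: iodomethane CI; lithium diisopropylamide [Li+].CC(C)[N-]C(C)C (Li of 9 only)
Why: in this dianion alkylation the first equivalent of base forms the dione enolate through C7 (which shields C5 and C10), the second forms the C4 ester enolate, and this more basic enolate should be methylated from the α face, opposite to the C5–C6, C10–C20 and C1–O bonds that all lie on the β face, which sets the C4 quaternary centre (methyl α, ester β and cis to C6).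

Step 6
Reactants: 11 2-(propan-2-yl)phenol
Product: 12 1-methoxy-2-(propan-2-yl)benzene
Conditions: MeI, K2CO3, acetone, reflux
Reagents that add atoms: iodomethane CI
Why: Williamson etherification of the phenol gives the O12 methyl ether, which also serves as the director for the next step.

Step 7
Reactants: 12 1-methoxy-2-(propan-2-yl)benzene
Product: 15 2-methoxy-3-(propan-2-yl)phenol, via [2-methoxy-3-(propan-2-yl)phenyl]lithium 13 (not isolated), via dimethyl [2-methoxy-3-(propan-2-yl)phenyl]boronate 14 (not isolated)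
Conditions: nBuLi, TMEDA, Et2O, 0 → 23 °C; B(OMe)3, −78 → 23 °C; 30% H2O2, AcOH, 0 → 23 °C
Reagents that add atoms: hydrogen peroxide OO; n-butyllithium [Li]CCCC (Li of 13 only); trimethyl borate COB(OC)OC (boron group of 14 only)
Why: methoxy-directed ortho-metalation can only occur at C11 (the other ortho position carries the isopropyl group), and borylation followed by oxidative C–B cleavage should give the C11 phenol.

Step 8
Reactants: 15 2-methoxy-3-(propan-2-yl)phenol
Product: 16 2-hydroxy-3-methoxy-4-(propan-2-yl)benzaldehyde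
Conditions: MgCl2, Et3N, (CH2O)n, MeCN, reflux
Reagents that add atoms: formaldehyde (as paraformaldehyde) C=O
Why: magnesium phenoxide-mediated ortho-formylation should deliver the formyl group to C9, the only free position ortho to the hydroxyl group.

Step 9
Reactants: 16 2-hydroxy-3-methoxy-4-(propan-2-yl)benzaldehyde
Product: 17 3-methoxy-4-(propan-2-yl)-2-(prop-2-en-1-yloxy)benzaldehyde
Conditions: allyl bromide, K2CO3, DMF, 50 °C
Reagents that add atoms: allyl bromide C=CCBr
Why: Williamson allylation protects O11 as an ether that survives organolithium, fluoride and amide bases and is later removed by palladium and formate.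

Step 10
Reactants: 17 3-methoxy-4-(propan-2-yl)-2-(prop-2-en-1-yloxy)benzaldehyde
Product: 19 3-methoxy-4-(propan-2-yl)-2-(prop-2-en-1-yloxy)phenol, via aryl formate 18 (not isolated)
Conditions: mCPBA, CH2Cl2, 23 °C; then K2CO3 (cat.), MeOH, 0 °C
Reagents that add atoms: 3-chloroperbenzoic acid OOC(=O)c1cccc(Cl)c1
Why: Baeyer–Villiger (Dakin-type) oxidation of the ortho-alkoxybenzaldehyde proceeds with aryl migration and is faster than epoxidation of the terminal allyl alkene, and methanolysis of the formate should give the C9 phenol.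

Step 11
Reactants: 19 3-methoxy-4-(propan-2-yl)-2-(prop-2-en-1-yloxy)phenol
Product: 20 6-bromo-3-methoxy-4-(propan-2-yl)-2-(prop-2-en-1-yloxy)phenol
Conditions: N-bromosuccinimide, MeCN, 0 °C
Reagents that add atoms: N-bromosuccinimide O=C1CCC(=O)N1Br
Why: electrophilic bromination is directed by the hydroxyl group to C8, its only free ortho position, since the para position carries the isopropyl group.

Step 12
Reactants: 20 6-bromo-3-methoxy-4-(propan-2-yl)-2-(prop-2-en-1-yloxy)phenol
Product: 23 3-methoxy-4-(propan-2-yl)-2-(prop-2-en-1-yloxy)-6-(trimethylsilyl)phenyl trifluoromethanesulfonate, via aryl trimethylsilyl ether 21 (not isolated), via lithium 2-silylphenolate 22 (not isolated)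
Conditions: (Me3Si)2NH, THF, 65 °C, evaporate; nBuLi, THF, −78 °C; (CF3SO2)2O, −78 °C
Reagents that add atoms: hexamethyldisilazane C[Si](C)(C)N[Si](C)(C)C; trifluoromethanesulfonic anhydride O=S(=O)(OS(=O)(=O)C(F)(F)F)C(F)(F)F; n-butyllithium [Li]CCCC (Li of 22 only)
Why: O-silylation, bromine–lithium exchange with retro-Brook 1,3-shift of silicon from oxygen to C8, and O-triflation of the resulting phenolate is the standard sequence to an ortho-silylaryl triflate, and the allyl ether tolerates the brief exposure to nBuLi at −78 °C.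

Step 13
Reactants: 10 tert-butyl (3aR,4S,7R,7aS)-7-[(tert-butyldimethylsilyl)oxy]-4-methyl-1,3-dioxooctahydro-1H-indene-4-carboxylate; 23 3-methoxy-4-(propan-2-yl)-2-(prop-2-en-1-yloxy)-6-(trimethylsilyl)phenyl trifluoromethanesulfonate
Product: 26 tert-butyl (1R,4S,5R,10S)-1-[(tert-butyldimethylsilyl)oxy]-12-methoxy-6,20-dioxo-11-(prop-2-en-1-yloxy)-9(10→20)-abeo-abieta-8,11,13-trien-19-oate, via cesium enolate of the dione 24 (not isolated), via aryne 25 (not isolated)
Conditions: CsF (3.5 equiv), MeCN, 23 → 50 °C, slow addition of 23 (1.2 equiv)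
Reagents that add atoms: cesium fluoride [Cs+].[F-] (Cs of 24 only; no reagent atom remains in 26)
Why: Fluoride deprotonates 10 (cesium enolate 24) and strips the silyl group of 23 so that triflate leaves and the aryne 25 (C8≡C9) forms; the enolate carbon C7 adds to C8, the aryl anion at C9 adds to the C20 carbonyl, and the benzocyclobutenoxide fragments (retro-aldol) with cleavage of C7–C20, so that C7–C8 and C9–C20 are made and the arene is inserted. The closest known reaction type is the aryne acyl-alkylation (C–C insertion) of 1,3-dicarbonyl compounds, which is documented for cyclic 1,3-diketones as a two-carbon ring expansion. Ring B is not closed by a cyclisation but arises from the five-membered dione ring by this expansion, the transient four-membered ring being formed in the 4-exo-trig mode. No stereocentre is created (C7 ends as CH2), and C5 and C10 are not touched because the only enolate present before and after the insertion runs through C7. Two regiochemical choices are needed: attack of C7 at C8 is secured by the C11 allyloxy group, which polarises the aryne so that the nucleophile enters at the remote carbon and the charge develops at C9 next to oxygen, and closure on C20 instead of C6 is expected because C6 is flanked by the fully substituted C4 with its methyl and tert-butyl ester, whereas C20 has only the C1 methine beside it. C-arylation over O-arylation and single insertion are favoured by keeping the aryne the limiting, slowly generated partner.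

Step 14
Reactants: 26 tert-butyl (1R,4S,5R,10S)-1-[(tert-butyldimethylsilyl)oxy]-12-methoxy-6,20-dioxo-11-(prop-2-en-1-yloxy)-9(10→20)-abeo-abieta-8,11,13-trien-19-oate
Product: 28 (1R,4S,5R,10S)-1-[(tert-butyldimethylsilyl)oxy]-12-methoxy-6,20-dioxo-11-(prop-2-en-1-yloxy)-9(10→20)-abeo-abieta-8,11,13-trien-19-oic acid, via trimethylsilyl ester 27 (not isolated)
Conditions: Me3SiOSO2CF3 (4 equiv), 2,6-lutidine (6 equiv), CH2Cl2, 0 °C; then aq. citric acid, THF
Reagents that add atoms: trimethylsilyl trifluoromethanesulfonate C[Si](C)(C)OS(=O)(=O)C(F)(F)F (silyl group of 27 only)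
Why: silyl-triflate-mediated tert-butyl ester cleavage (alkyl–oxygen scission with loss of isobutene) should spare the secondary silyl ether and the allyl and methyl ethers, and silyl enol ethers formed at the ketones are hydrolysed in the work-up.

Step 15
Reactants: 28 (1R,4S,5R,10S)-1-[(tert-butyldimethylsilyl)oxy]-12-methoxy-6,20-dioxo-11-(prop-2-en-1-yloxy)-9(10→20)-abeo-abieta-8,11,13-trien-19-oic acid
Product: 30 (1R,4S,5R,10S)-1-[(tert-butyldimethylsilyl)oxy]-12-methoxy-20-oxo-11-(prop-2-en-1-yloxy)-9(10→20)-abeo-abieta-6,8,11,13-tetraen-19,6-olide, via mixed trifluoroacetic anhydride 29 (not isolated)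
Conditions: (CF3CO)2O (1.5 equiv), Et3N (3 equiv), CH2Cl2, 0 → 23 °C
Reagents that add atoms: trifluoroacetic anhydride O=C(OC(=O)C(F)(F)F)C(F)(F)F (acyl group of 29 only)
Why: enol lactonisation of the γ-keto acid through its mixed anhydride should occur toward the acidic benzylic C7 to give the arene-conjugated C6=C7 enol ester, and only the cis relation of C19 and C6 on C4–C5 allows the five-membered ring, which from here on locks C5.

Step 16
Reactants: 30 (1R,4S,5R,10S)-1-[(tert-butyldimethylsilyl)oxy]-12-methoxy-20-oxo-11-(prop-2-en-1-yloxy)-9(10→20)-abeo-abieta-6,8,11,13-tetraen-19,6-olide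
Product: 32 (1R,4S,5R)-1-[(tert-butyldimethylsilyl)oxy]-12-methoxy-11-(prop-2-en-1-yloxy)-20-[(trifluoromethanesulfonyl)oxy]-9(10→20)-abeo-abieta-6,8,10(20),11,13-pentaen-19,6-olide, via potassium enolate 31 (not isolated)
Conditions: KN(SiMe3)2, THF, −78 °C; PhN(SO2CF3)2, −78 → 0 °C
Reagents that add atoms: N-phenylbis(trifluoromethanesulfonimide) O=S(=O)(N(c1ccccc1)S(=O)(=O)C(F)(F)F)C(F)(F)F; potassium bis(trimethylsilyl)amide C[Si](C)(C)[N-][Si](C)(C)C.[K+] (K of 31 only)
Why: C10–H is the only α-hydrogen of the C20 aryl ketone, so enolate formation and O-triflation are regiospecific, and the low temperature holds back β-elimination of the C1 silyloxy group.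

Step 17
Reactants: 32 (1R,4S,5R)-1-[(tert-butyldimethylsilyl)oxy]-12-methoxy-11-(prop-2-en-1-yloxy)-20-[(trifluoromethanesulfonyl)oxy]-9(10→20)-abeo-abieta-6,8,10(20),11,13-pentaen-19,6-olide
Product: 33 (1R,4S,5R)-1-[(tert-butyldimethylsilyl)oxy]-11-hydroxy-12-methoxy-9(10→20)-abeo-abieta-6,8,10(20),11,13-pentaen-19,6-olide
Conditions: Pd(OAc)2 (10 mol%), PPh3 (40 mol%), HCO2H, Et3N, DMF, 60 °C
Reagents that add atoms: none
Why: palladium-catalysed formate hydrogenolysis should reduce the enol triflate to the C10=C20 alkene and, through a π-allylpalladium intermediate (Tsuji–Trost deallylation), cleave the allyl aryl ether in the same operation, which frees the C11 phenol under neutral conditions.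

Step 18
Reactants: 33 (1R,4S,5R)-1-[(tert-butyldimethylsilyl)oxy]-11-hydroxy-12-methoxy-9(10→20)-abeo-abieta-6,8,10(20),11,13-pentaen-19,6-olide
Product: 34 (1R,4S,5R)-1-[(tert-butyldimethylsilyl)oxy]-12-methoxy-11,14-dioxo-9(10→20)-abeo-abieta-6,8,10(20),12-tetraen-19,6-olide
Conditions: K2[ON(SO3)2] (3 equiv), KH2PO4 buffer (pH 6), acetone/H2O, 0 → 23 °C
Reagents that add atoms: potassium nitrosodisulfonate [K+].[K+].[O]N(S(=O)(=O)[O-])S(=O)(=O)[O-]
Why: Teuber oxidation of a phenol with a free para position (C14–H) should give the para-quinone with oxygen delivered to C14, under buffered conditions that leave the enol lactone and the allylic silyl ether alone.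

Step 19
Reactants: 34 (1R,4S,5R)-1-[(tert-butyldimethylsilyl)oxy]-12-methoxy-11,14-dioxo-9(10→20)-abeo-abieta-6,8,10(20),12-tetraen-19,6-olide
Product: 36 (1R,4S,5R)-1-[(tert-butyldimethylsilyl)oxy]-12-hydroxy-11,14-dioxo-9(10→20)-abeo-abieta-6,8,10(20),12-tetraen-19,6-olide, via dichloroboryl ether 35 (not isolated)
Conditions: BCl3 (2 equiv), CH2Cl2, −78 °C; then pH 7 buffer
Reagents that add atoms: boron trichloride ClB(Cl)Cl (boron group of 35 only)
Why: chelation-assisted cleavage of the vinylogous methyl ester (boron held between the C11 carbonyl and O12) is fast at −78 °C, where the enol lactone and the silyl ether should survive.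

Step 20
Reactants: 36 (1R,4S,5R)-1-[(tert-butyldimethylsilyl)oxy]-12-hydroxy-11,14-dioxo-9(10→20)-abeo-abieta-6,8,10(20),12-tetraen-19,6-olide
Product: 37 (1R,4S,5R)-1,12-dihydroxy-11,14-dioxo-9(10→20)-abeo-abieta-6,8,10(20),12-tetraen-19,6-olide
Conditions: HF·pyridine, THF, 0 → 23 °C
Reagents that add atoms: none
Why: fluoride desilylation under mildly acidic, non-nucleophilic conditions should free the C1 alcohol without opening the base-sensitive enol lactone, the quinone ring making the allylic alcohol resistant to ionisation.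

**Compound list**

1 | 1,1,3,3-tetramethoxypropane | COC(OC)CC(OC)OC | starting material
2 | sodium (E)-3-oxoprop-1-en-1-olate | [Na+].[O-]/C=C/C=O | intermediate
3 | (2E)-3-[(tert-butyldimethylsilyl)oxy]prop-2-enal | O=C/C=C/O[Si](C)(C)C(C)(C)C | intermediate
4 | tert-butyl (triphenyl-λ5-phosphanylidene)acetate | CC(C)(C)OC(=O)C=P(c1ccccc1)(c1ccccc1)c1ccccc1 | starting material
5 | tert-butyl (2E,4E)-5-[(tert-butyldimethylsilyl)oxy]penta-2,4-dienoate | CC(C)(C)OC(=O)/C=C/C=C/O[Si](C)(C)C(C)(C)C | intermediate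
6 | cyclopent-4-ene-1,3-dione | O=C1CC(=O)C=C1 | starting material
7 | tert-butyl (3aR,4S,7R,7aS)-7-[(tert-butyldimethylsilyl)oxy]-1,3-dioxo-2,3,3a,4,7,7a-hexahydro-1H-indene-4-carboxylate | CC(C)(C)OC(=O)[C@H]1C=C[C@@H](O[Si](C)(C)C(C)(C)C)[C@H]2C(=O)CC(=O)[C@@H]12 | intermediate
8 | tert-butyl (3aR,4S,7R,7aS)-7-[(tert-butyldimethylsilyl)oxy]-1,3-dioxooctahydro-1H-indene-4-carboxylate | CC(C)(C)OC(=O)[C@H]1CC[C@@H](O[Si](C)(C)C(C)(C)C)[C@H]2C(=O)CC(=O)[C@@H]12 | intermediate
9 | dilithium dianion of 8 (C4 ester enolate and dione enolate) | CC(C)(C)OC([O-])=C1CC[C@@H](O[Si](C)(C)C(C)(C)C)[C@H]2C(=O)C=C([O-])[C@@H]12.[Li+].[Li+] | intermediate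
10 | tert-butyl (3aR,4S,7R,7aS)-7-[(tert-butyldimethylsilyl)oxy]-4-methyl-1,3-dioxooctahydro-1H-indene-4-carboxylate | CC(C)(C)OC(=O)[C@@]1(C)CC[C@@H](O[Si](C)(C)C(C)(C)C)[C@H]2C(=O)CC(=O)[C@@H]12 | intermediate
11 | 2-(propan-2-yl)phenol | CC(C)c1ccccc1O | starting material
12 | 1-methoxy-2-(propan-2-yl)benzene | CC(C)c1ccccc1OC | intermediate
13 | [2-methoxy-3-(propan-2-yl)phenyl]lithium | [Li]c1cccc(C(C)C)c1OC | intermediate
14 | dimethyl [2-methoxy-3-(propan-2-yl)phenyl]boronate | COB(OC)c1cccc(C(C)C)c1OC | intermediate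
15 | 2-methoxy-3-(propan-2-yl)phenol | CC(C)c1cccc(O)c1OC | intermediate
16 | 2-hydroxy-3-methoxy-4-(propan-2-yl)benzaldehyde | CC(C)c1ccc(C=O)c(O)c1OC | intermediate
17 | 3-methoxy-4-(propan-2-yl)-2-(prop-2-en-1-yloxy)benzaldehyde | CC(C)c1ccc(C=O)c(OCC=C)c1OC | intermediate
18 | 3-methoxy-4-(propan-2-yl)-2-(prop-2-en-1-yloxy)phenyl formate | CC(C)c1ccc(OC=O)c(OCC=C)c1OC | intermediate
19 | 3-methoxy-4-(propan-2-yl)-2-(prop-2-en-1-yloxy)phenol | CC(C)c1ccc(O)c(OCC=C)c1OC | intermediate
20 | 6-bromo-3-methoxy-4-(propan-2-yl)-2-(prop-2-en-1-yloxy)phenol | CC(C)c1cc(Br)c(O)c(OCC=C)c1OC | intermediate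
21 | [6-bromo-3-methoxy-4-(propan-2-yl)-2-(prop-2-en-1-yloxy)phenoxy]trimethylsilane | CC(C)c1cc(Br)c(O[Si](C)(C)C)c(OCC=C)c1OC | intermediate
22 | lithium 3-methoxy-4-(propan-2-yl)-2-(prop-2-en-1-yloxy)-6-(trimethylsilyl)phenolate | [Li+].CC(C)c1cc([Si](C)(C)C)c([O-])c(OCC=C)c1OC | intermediate
23 | 3-methoxy-4-(propan-2-yl)-2-(prop-2-en-1-yloxy)-6-(trimethylsilyl)phenyl trifluoromethanesulfonate | CC(C)c1cc([Si](C)(C)C)c(OS(=O)(=O)C(F)(F)F)c(OCC=C)c1OC | intermediate
24 | cesium enolate of 10 | [Cs+].CC(C)(C)OC(=O)[C@@]1(C)CC[C@@H](O[Si](C)(C)C(C)(C)C)[C@H]2C(=O)C=C([O-])[C@@H]12 | intermediate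
25 | 4-methoxy-5-(propan-2-yl)-3-(prop-2-en-1-yloxy)-1,2-didehydrobenzene (aryne C8≡C9) | CC(C)C1=CC#CC(OCC=C)=C1OC | intermediate
26 | tert-butyl (1R,4S,5R,10S)-1-[(tert-butyldimethylsilyl)oxy]-12-methoxy-6,20-dioxo-11-(prop-2-en-1-yloxy)-9(10→20)-abeo-abieta-8,11,13-trien-19-oate | CC(C)(C)OC(=O)[C@@]1(C)CC[C@@H](O[Si](C)(C)C(C)(C)C)[C@H]2C(=O)c3c(OCC=C)c(OC)c(C(C)C)cc3CC(=O)[C@@H]12 | intermediate
27 | trimethylsilyl ester of 28 | C[Si](C)(C)OC(=O)[C@@]1(C)CC[C@@H](O[Si](C)(C)C(C)(C)C)[C@H]2C(=O)c3c(OCC=C)c(OC)c(C(C)C)cc3CC(=O)[C@@H]12 | intermediate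
28 | (1R,4S,5R,10S)-1-[(tert-butyldimethylsilyl)oxy]-12-methoxy-6,20-dioxo-11-(prop-2-en-1-yloxy)-9(10→20)-abeo-abieta-8,11,13-trien-19-oic acid | OC(=O)[C@@]1(C)CC[C@@H](O[Si](C)(C)C(C)(C)C)[C@H]2C(=O)c3c(OCC=C)c(OC)c(C(C)C)cc3CC(=O)[C@@H]12 | intermediate
29 | mixed anhydride of 28 with trifluoroacetic acid | FC(F)(F)C(=O)OC(=O)[C@@]1(C)CC[C@@H](O[Si](C)(C)C(C)(C)C)[C@H]2C(=O)c3c(OCC=C)c(OC)c(C(C)C)cc3CC(=O)[C@@H]12 | intermediate
30 | (1R,4S,5R,10S)-1-[(tert-butyldimethylsilyl)oxy]-12-methoxy-20-oxo-11-(prop-2-en-1-yloxy)-9(10→20)-abeo-abieta-6,8,11,13-tetraen-19,6-olide | CC(C)c1cc2C=C3OC(=O)[C@@]4(C)CC[C@@H](O[Si](C)(C)C(C)(C)C)[C@@H](C(=O)c2c(OCC=C)c1OC)[C@@H]34 | intermediate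
31 | potassium C10=C20 enolate of 30 | [K+].CC(C)c1cc2C=C3OC(=O)[C@@]4(C)CC[C@@H](O[Si](C)(C)C(C)(C)C)C(=C([O-])c2c(OCC=C)c1OC)[C@@H]34 | intermediate
32 | (1R,4S,5R)-1-[(tert-butyldimethylsilyl)oxy]-12-methoxy-11-(prop-2-en-1-yloxy)-20-[(trifluoromethanesulfonyl)oxy]-9(10→20)-abeo-abieta-6,8,10(20),11,13-pentaen-19,6-olide | CC(C)c1cc2C=C3OC(=O)[C@@]4(C)CC[C@@H](O[Si](C)(C)C(C)(C)C)C(=C(OS(=O)(=O)C(F)(F)F)c2c(OCC=C)c1OC)[C@@H]34 | intermediate
33 | (1R,4S,5R)-1-[(tert-butyldimethylsilyl)oxy]-11-hydroxy-12-methoxy-9(10→20)-abeo-abieta-6,8,10(20),11,13-pentaen-19,6-olide | CC(C)c1cc2C=C3OC(=O)[C@@]4(C)CC[C@@H](O[Si](C)(C)C(C)(C)C)C(=Cc2c(O)c1OC)[C@@H]34 | intermediate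
34 | (1R,4S,5R)-1-[(tert-butyldimethylsilyl)oxy]-12-methoxy-11,14-dioxo-9(10→20)-abeo-abieta-6,8,10(20),12-tetraen-19,6-olide | CC(C)C1=C(OC)C(=O)C2=C(C=C3OC(=O)[C@@]4(C)CC[C@@H](O[Si](C)(C)C(C)(C)C)C(=C2)[C@@H]34)C1=O | intermediate
35 | O12-dichloroboryl ether of 36 | CC(C)C1=C(OB(Cl)Cl)C(=O)C2=C(C=C3OC(=O)[C@@]4(C)CC[C@@H](O[Si](C)(C)C(C)(C)C)C(=C2)[C@@H]34)C1=O | intermediate
36 | (1R,4S,5R)-1-[(tert-butyldimethylsilyl)oxy]-12-hydroxy-11,14-dioxo-9(10→20)-abeo-abieta-6,8,10(20),12-tetraen-19,6-olide | CC(C)C1=C(O)C(=O)C2=C(C=C3OC(=O)[C@@]4(C)CC[C@@H](O[Si](C)(C)C(C)(C)C)C(=C2)[C@@H]34)C1=O | intermediate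
37 | (1R,4S,5R)-1,12-dihydroxy-11,14-dioxo-9(10→20)-abeo-abieta-6,8,10(20),12-tetraen-19,6-olide | CC(C)C1=C(O)C(=O)C2=C(C=C3OC(=O)[C@@]4(C)CC[C@@H](O)C(=C2)[C@@H]34)C1=O | target

**Step count**

Total steps: 20. Longest linear sequence: 15 steps (steps 6–12, step 13, steps 14–20).

**Steps most likely to fail**

Step 13 (aryne insertion). What may go wrong: the aryl anion at C9 may close on the C6 carbonyl instead of C20, which inserts the arene into C6–C7 and gives a constitutional isomer; it may also be protonated by not yet ionised acidic dione before it closes, which leaves plain C7 arylation, and O-arylation of the enolate is a further drain. Fallback (sets out from 10, returns at 26): the two carbonyl carbons are told apart by their distance from O1, and the insertion is moved to an open-chain β-keto ester in which only one ketone is available. Periodate cleavage of the dione (NaIO4, aqueous dioxane) excises C7 and should give the cis-6,20-dicarboxylic acid F1. Desilylation (HF·pyridine) and warming let the C1 hydroxyl lactonise with the only carboxyl it can reach in a five-membered ring, the C6 acid, to give the lactone acid F2 with C20 as the free acid. Activation with 1,1'-carbonyldiimidazole and C-acylation of Mg(O2CCH2CO2CH3)2 give the β-keto ester F3 (C20 ketone, new CH2 = C7). Aryne acyl-alkylation of F3 with 23 (CsF, MeCN, 80 °C), the parent case of this reaction, gives the ortho-acylaryl acetate F4 with C9–C20 and C8–C7 fixed by the same inductive control. Dieckmann-type closure of the arylacetate enolate (KOtBu, THF, 0 °C) on the lactone carbonyl C6 forms ring B and frees O1, giving the cyclic β-keto ester F5. Silylation (tBuMe2SiOSO2CF3, 2,6-lutidine) gives the silyl ether F6, and Krapcho demethoxycarbonylation (LiCl, wet DMSO, 120 °C) returns 26.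

Step 3 (catalytic asymmetric Diels–Alder). What may go wrong: the adduct enolises to an acidic 1,3-dione that can bind or protonate the oxazaborolidinium catalyst, so that turnover stalls and the uncatalysed racemic pathway takes over; the acid may also desilylate the push–pull diene. Fallback (sets out from 5 and 6, returns at 7): the cycloaddition is run thermally (toluene, 60 °C, no catalyst), which should give the same all-cis endo adduct as the racemate, that is 7 together with its enantiomer F7. The acidic dione is then resolved by classical salt formation with 1-phenylethylamine (using the enantiomer that precipitates 7), crystallisation of the less soluble diastereomeric ammonium enolate F8 and liberation of 7 with dilute citric acid.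

Step 5 (dianion methylation). What may go wrong: the second deprotonation may take place at C5 or C10 of the dione enolate instead of C4, or methyl iodide may be consumed at C7 or at oxygen of the dione enolate, so that the quaternary centre forms with poor site selectivity. Fallback (sets out from 3, returns at 10): the methyl group is brought in with the diene. Wittig olefination of 3 with tert-butyl 2-(triphenyl-λ5-phosphanylidene)propanoate gives the (2E,4E)-2-methyl dienoate F9, whose ester is still the outside substituent. Its Diels–Alder reaction with 6 under the catalyst of step 3 (enantiomer chosen for F10), helped by high pressure (10 kbar) because the terminus now carries an inside methyl group, should give the C4-quaternary adduct F10 directly, and hydrogenation (H2, Pd/C (10% palladium on carbon), EtOAc) returns 10.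

**Further compounds**

F1 | step 13 | cis-6,20-dicarboxylic acid from 10 after excision of C7 (C1 silyl ether, C4 methyl and tert-butyl ester kept) | CC(C)(C)OC(=O)[C@@]1(C)CC[C@@H](O[Si](C)(C)C(C)(C)C)[C@@H](C(O)=O)[C@H]1C(O)=O
F2 | step 13 | lactone acid: C6(=O)–O–C1 γ-lactone with free C20 carboxylic acid | CC(C)(C)OC(=O)[C@@]1(C)CC[C@H]2OC(=O)[C@@H]1[C@@H]2C(O)=O
F3 | step 13 | methyl β-keto ester at C20 (C20 ketone, C7 methylene) of lactone F2 | CC(C)(C)OC(=O)[C@@]1(C)CC[C@H]2OC(=O)[C@@H]1[C@@H]2C(=O)CC(=O)OC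
F4 | step 13 | ortho-acylaryl acetate: C9–C20 aryl ketone and C8–C7H2–CO2CH3 on the lactone | CC(C)(C)OC(=O)[C@@]1(C)CC[C@H]2OC(=O)[C@@H]1[C@@H]2C(=O)c1c(OCC=C)c(OC)c(C(C)C)cc1CC(=O)OC
F5 | step 13 | ring B β-keto ester (C7 methoxycarbonyl, C6 ketone, C20 ketone) with free C1 hydroxyl | CC(C)(C)OC(=O)[C@@]1(C)CC[C@@H](O)[C@H]2C(=O)c3c(OCC=C)c(OC)c(C(C)C)cc3C(C(=O)OC)C(=O)[C@@H]12
F6 | step 13 | C1 tert-butyldimethylsilyl ether of F5 | CC(C)(C)OC(=O)[C@@]1(C)CC[C@@H](O[Si](C)(C)C(C)(C)C)[C@H]2C(=O)c3c(OCC=C)c(OC)c(C(C)C)cc3C(C(=O)OC)C(=O)[C@@H]12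
F7 | step 3 | tert-butyl (3aS,4R,7S,7aR)-7-[(tert-butyldimethylsilyl)oxy]-1,3-dioxo-2,3,3a,4,7,7a-hexahydro-1H-indene-4-carboxylate (enantiomer of 7) | CC(C)(C)OC(=O)[C@@H]1C=C[C@H](O[Si](C)(C)C(C)(C)C)[C@@H]2C(=O)CC(=O)[C@H]12
F8 | step 3 | 1-phenylethylammonium enolate salt of 7 (one enantiomer of the amine, whose configuration the SMILES omits) | CC([NH3+])c1ccccc1.CC(C)(C)OC(=O)[C@H]1C=C[C@@H](O[Si](C)(C)C(C)(C)C)[C@H]2C(=O)C=C([O-])[C@@H]12
F9 | step 5 | tert-butyl (2E,4E)-5-[(tert-butyldimethylsilyl)oxy]-2-methylpenta-2,4-dienoate | CC(C)(C)OC(=O)/C(C)=C/C=C/O[Si](C)(C)C(C)(C)C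
F10 | step 5 | tert-butyl (3aR,4S,7R,7aS)-7-[(tert-butyldimethylsilyl)oxy]-4-methyl-1,3-dioxo-2,3,3a,4,7,7a-hexahydro-1H-indene-4-carboxylate | CC(C)(C)OC(=O)[C@@]1(C)C=C[C@@H](O[Si](C)(C)C(C)(C)C)[C@H]2C(=O)CC(=O)[C@@H]12
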